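All runs come from a simulation with constants of no real substance.

The product, complex with three exchanged, appears when incoming ligand replaces leaving ligand on starting complex, and I read this as stepwise exchange through complexes with one and two exchanged.

| setting | south-west | west | flask |
|---|---|---|---|
| starting complex | 0.10 M | 0.10 M | 0.10 M |
| incoming ligand | 0.40 M | 0.20 M | 0.400 M |
| temperature | 110 °C | 110 °C | 110 °C |
| remark | the very flask that is asked about, followed so far | run made earlier |  |
| time |  |  | 1.0 h |

| run | time / min | complex with three exchanged / % | starting complex / % |
|---|---|---|---|
| south-west | 4.00 | 9.2 | 6.5 |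
| south-west | 6.00 | 9.8 | 2.8 |
| south-west | 10.0 | 10.5 | 3.5 |
| south-west | 20.0 | 9.8 | 2.9 |
| south-west | 30.0 | 9.4 | 2.9 |
| south-west | 50.0 | 10.3 | 3.0 |
| west | 4.00 | 3.6 | 24.7 |
| west | 8.00 | 3.0 | 12.5 |
| west | 12.0 | 3.2 | 9.6 |
| west | 15.0 | 3.4 | 9.0 |
| west | 20.0 | 2.5 | 8.0 |
| west | 25.0 | 2.5 | 8.5 |

(scatter of a reading: 0.5 percentage points)

- Tuesday's: at 1.0 h add incoming ligand, 50.0% of the amount charged, then wait 1.0 h
- Monday's: at 1.0 h raise the temperature by 15 K, then wait 1.0 h
- Saturday's: change nothing and wait 1.0 h more
- Friday's: at 1.0 h take out 90% of the leaving ligand then present, then wait 1.0 h

- complex with three exchanged, in percent of the starting complex first charged, at 1.0 h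
- the remedy with the largest gain of complex with three exchanged, or "none" below 2 percentage points (Tuesday's / Monday's / Saturday's / Friday's / none)
- complex with three exchanged present, in percent of the starting complex first charged, after Monday's
- complex with three exchanged present, in percent of the starting complex first charged, after Friday's

- what is added takes up no volume worth counting
- the earlier runs were read with a standard deviation of 0.5 percentage points
- the earlier runs do not show what temperature does; that part of a forecast is a guess

In the first minutes starting complex falls roughly as a pseudo-first-order decay whose pace goes with incoming ligand. Its half-life, read at 4.00 min, is 1.01 min in the south-west flask. In the west run it is 1.98 min, twice as long, on half the ligand.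

By 6.00 min the south-west readings are flat within their scatter, and they stay so to 50.0 min. Product averages 9.96% and starting complex 3.02%, so their ratio is 3.30. On this scheme the unread remainder, 87.0% of the charge, sits in the one- and two-exchanged forms. Splitting it evenly gives 1.60 exchanges per complex.

Each exchange uses one incoming ligand and frees one leaving ligand. With 4.00 incoming ligands charged per complex, the exchange ratio, free incoming over leaving ligand, is therefore 1.49. If each step stands at equilibrium at a fixed temperature, product over starting complex goes as the cube of this ratio, and the plateau constant, that quotient divided by the cubed exchange ratio, reads 0.990 from the south-west readings.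

The west plateau gives a quotient of 0.329. The cube rule then asks for a west ratio of 0.693, or 1.18 exchanges per complex, which the west balance permits.

So I expect about 9.96% in the flask at 1.0 h, and little change from waiting on so flat a plateau. Taking out leaving ligand multiplies the exchange ratio at that instant by 10.0, and adding incoming ligand by 1.83, so Friday's pushes harder, though exchange then pulls the ratio back. The runs show nothing about heating.

The forecast gives 10% now, 10% after Monday's and 27% after Friday's, and picks Friday's: “ratio about 3.5, product about 27%, so Friday's wins”.

The flask gives 9.90% and Friday's, with 26.1% after Friday's and 6.63% after Monday's. The gains are 16 percentage points for Friday's, 7.3 points for Tuesday's, −0.11 points for Saturday's and −3.3 points for Monday's.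

    incoming ligand → decomposition product (k = 1.90 × 10⁻⁴ min⁻¹, Ea = 126 kJ mol⁻¹)
    complex with two exchanged + incoming ligand ⇌ leaving ligand + complex with three exchanged (K = 0.170, k = 6.40 L mol⁻¹ min⁻¹, Ea = 67.0 kJ mol⁻¹, ΔH = −32.0 kJ mol⁻¹)
    complex with one exchanged + incoming ligand ⇌ leaving ligand + complex with two exchanged (K = 0.460, k = 3.10 L mol⁻¹ min⁻¹, Ea = 80.0 kJ mol⁻¹, ΔH = −18.0 kJ mol⁻¹)
    starting complex + incoming ligand ⇌ leaving ligand + complex with one exchanged (K = 11.0, k = 2.80 L mol⁻¹ min⁻¹, Ea = 86.0 kJ mol⁻¹, ΔH = 20.0 kJ mol⁻¹)
    (constants at 110 °C)

At 1.0 h in this flask the relaxation half-life of the product-forming step taken by itself, both ways together, 0.0872 min, is short against the time, and that of the first exchange, 0.934 min, is longer, though still minutes against an hour. This flask's exchange ratio is then 1.58, so the plateau constant gives a quotient of 3.90 against the 3.42 that stands there. In the neighbour flask with 0.040 M of starting complex the ratio at 1.0 h is 3.88, and the constant gives 57.8 against 50.1, with 29.5% product.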